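The C4–O bond of the all-cis unit A (2R,3R,4R) in the C4–O–C4 ether is cut first (4-ketone of unit A plus the 4-ol of the 2,3-trans-3,4-cis unit B, 2S,3R,4R), then O1–C8a and C8–O in each flavan, then the C4–C4a aryl ketone bond and the C2–C3 aldol bond.
Enabling feature: in ring A of both units O1 on C8a and the hydroxyl on C8 are neighbours and O7 sits next to C8, the pattern left when a tethered alkoxide and an oxygen electrophile add across the C8–C8a bond of a 3-alkoxybenzyne; fluorine is placed on C8a so that the proton lost, C8–H, lies between F and O7.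
Forward: the C2–C3–C4 chain is joined first (glycolate aldol, Weinreb ketone synthesis with the fluoroaryl Grignard reagent), ring C is closed last onto the finished rings A and B by the aryne step, once for each unit from one common open-chain alcohol, and the two flavans are joined by reductive etherification before global debenzylation.
Stereochemistry: the oxazolidinone auxiliary sets C2 and C3 of unit A (syn aldol); zinc chelation by O3 sets C4 anti to O3 in the open chain; C2 of unit B comes from oxidation and a second chelation-controlled reduction; C4 of unit A is set again at the end by hydride delivery anti to O3, while C4 of unit B is carried through.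

Key step: step 10

Remark: the target is read as the C4–O–C4 ether of an all-cis (2R,3R,4R) flavan-3,4-diol (unit A) and a 2,3-trans-3,4-cis (2S,3R,4R) flavan-3,4-diol (unit B); ring positions are given in flavan numbering (O1, C2, C3, C4, C4a, C5 to C8, C8a), also for the carbons of open-chain precursors that become these atoms.

Step 1
Reactants: 1 (S)-4-benzyloxazolidin-2-one; 2 benzyloxyacetyl chloride
Product: 3 (S)-4-benzyl-3-(benzyloxyacetyl)oxazolidin-2-one
Conditions: Et3N, DMAP (cat.), CH2Cl2, 0 °C → rt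
Reagents that add atoms: none
Why: N-Acylation of the oxazolidinone by the acid chloride under DMAP catalysis (nucleophilic acyl substitution) is routine for glycolate imides and touches no stereocentre.

Step 2
Reactants: 3 N-(benzyloxyacetyl)oxazolidinone; 4 4-(benzyloxy)benzaldehyde
Product: 7 (4S)-4-benzyl-3-[(2S,3R)-2-(benzyloxy)-3-[4-(benzyloxy)phenyl]-3-hydroxypropanoyl]oxazolidin-2-one, via Z dibutylboron enolate 5 (not isolated), via dibutylboron aldolate 6 (not isolated)
Conditions: n-Bu2BOTf, Et3N, CH2Cl2, −78 → 0 °C; 4, −78 → 0 °C; pH 7 buffer (NaH2PO4/Na2HPO4), MeOH, 30% H2O2, 0 °C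
Reagents that add atoms: none
Why: Evans syn aldol reaction: the Z boron enolate 5 reacts through a closed Zimmerman–Traxler chair on the enolate face away from the auxiliary benzyl group with the imide carbonyls opposed, which sets the benzyloxy-bearing carbon (2S) and the carbinol carbon (3R) syn to each other.

Step 3
Reactants: 7 syn aldol adduct
Product: 8 (2S,3R)-2-(benzyloxy)-3-[4-(benzyloxy)phenyl]-3-hydroxy-N-methoxy-N-methylpropanamide
Conditions: MeNHOMe·HCl, AlMe3, CH2Cl2, −20 → 0 °C; aq. potassium sodium tartrate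
Reagents that add atoms: N,O-dimethylhydroxylamine hydrochloride, CNOC.Cl
Why: Weinreb amide formation by aluminium amide transamidation of the imide, assisted by the free β-hydroxyl, releases the auxiliary for re-use and leaves both stereocentres untouched.

Step 4
Reactants: 8 Weinreb amide
Product: 9 (2S,3R)-2-(benzyloxy)-3-[4-(benzyloxy)phenyl]-N-methoxy-N-methyl-3-(triethylsilyloxy)propanamide
Conditions: Et3SiCl, imidazole, DMF, 0 °C → rt
Reagents that add atoms: chlorotriethylsilane, CC[Si](Cl)(CC)CC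
Why: Silyl ether formation on the secondary alcohol masks the β-hydroxyl, so that it neither consumes the Grignard reagent of step 6 nor offers a second chelation site in step 7.

Step 5
Reactants: 10 4-bromo-3-fluorophenol; 11 benzyl bromide
Product: 12 4-(benzyloxy)-1-bromo-2-fluorobenzene
Conditions: K2CO3, DMF, rt
Reagents that add atoms: none
Why: Williamson ether synthesis on the phenoxide; the aryl C–Br and C–F bonds are inert under these conditions.

Step 6
Reactants: 9 silylated Weinreb amide; 12 aryl bromide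
Product: 14 (2S,3R)-2-(benzyloxy)-1-[4-(benzyloxy)-2-fluorophenyl]-3-[4-(benzyloxy)phenyl]-3-(triethylsilyloxy)propan-1-one, via aryl Grignard reagent 13 (not isolated)
Conditions: 12, iPrMgCl·LiCl, THF, 0 °C → rt; then 9, −20 → 0 °C; aq. NH4Cl
Reagents that add atoms: none
Why: Bromine–magnesium exchange followed by Weinreb ketone synthesis: the chelated tetrahedral adduct stops at the ketone stage and frees the carbonyl only on work-up, so the α-benzyloxy centre should not epimerise, and the ortho-fluoroaryl Grignard reagent 13 should not lose fluoride at or below room temperature.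

Step 7
Reactants: 14 α-benzyloxy aryl ketone
Product: 15 (1R,2R,3R)-2-(benzyloxy)-1-[4-(benzyloxy)-2-fluorophenyl]-3-[4-(benzyloxy)phenyl]-3-(triethylsilyloxy)propan-1-ol
Conditions: Zn(BH4)2, Et2O, −20 → 0 °C
Reagents that add atoms: none
Why: Chelation-controlled (Cram chelate) reduction: divalent zinc bridges the carbonyl and the α-benzyloxy oxygen, hydride enters opposite the silyloxybenzyl branch and the new carbinol centre (1R, the future C4) is formed anti to the benzyloxy group, the silylated β-oxygen being unable to chelate.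

Step 8
Reactants: 15 anti alcohol
Product: 16 (1R,2S,3R)-2-(benzyloxy)-1-[4-(benzyloxy)phenyl]-3-[4-(benzyloxy)-2-fluorophenyl]-1-(triethylsilyloxy)-3-(triisopropylsilyloxy)propane
Conditions: iPr3SiOTf, 2,6-lutidine, CH2Cl2, 0 °C → rt
Reagents that add atoms: triisopropylsilyl trifluoromethanesulfonate, CC(C)[Si](OS(=O)(=O)C(F)(F)F)(C(C)C)C(C)C
Why: Silylation of the hindered benzylic alcohol with the silyl triflate and a hindered base; the triisopropylsilyl group is chosen because it survives lithium amide bases and does not migrate to a neighbouring alkoxide.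

Step 9
Reactants: 16 bis-silyl ether
Product: 17 (1R,2S,3R)-2-(benzyloxy)-1-[4-(benzyloxy)phenyl]-3-[4-(benzyloxy)-2-fluorophenyl]-3-(triisopropylsilyloxy)propan-1-ol
Conditions: HF·pyridine, pyridine, THF, 0 °C
Reagents that add atoms: none
Why: Selective desilylation: pyridine-buffered HF cleaves the triethylsilyl ether far faster than the triisopropylsilyl ether, so only the hydroxyl that will become O1 is freed.

Step 10
Reactants: 17 open-chain fluoroaryl alcohol
Product: 22 (2R,3S,4R)-3,7-bis(benzyloxy)-2-[4-(benzyloxy)phenyl]-4-(triisopropylsilyloxy)chroman-8-ol, via C8-lithiated fluoroarene alkoxide 18 (not isolated), via aryne alkoxide 19 (not isolated), via 8-lithioflavan 20 (not isolated), via C8 dimethyl boronate 21 (not isolated)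
Conditions: lithium 2,2,6,6-tetramethylpiperidide (3.5 equiv), THF, −78 → −20 °C; B(OMe)3, −78 → 0 °C; 30% H2O2, aq. NaOH, 0 °C
Reagents that add atoms: hydrogen peroxide, OO
Why: Lithium tetramethylpiperidide deprotonates the C2 hydroxyl and the C8 hydrogen, the only hydrogen ortho to fluorine and the one flanked by F (on C8a) and the O7 benzyl ether (18); on warming LiF is lost to give the C8–C8a aryne 19, a 3-alkoxybenzyne. The tethered C2 alkoxide adds to C8a, closing ring C in a 6-exo-dig mode, and leaves the carbanion on C8 (20), where the inductive effect of O7 and O1 and lithium chelation hold it. B(OMe)3 converts 20 into boronate 21 and alkaline H2O2 oxidises the C–B bond to C–O, so that O1–C8a and C8–O are both formed in one flask without acid. The closest known reaction type is the anionic aryne cyclisation of fluoroarenes carrying a tethered oxygen, nitrogen or carbon nucleophile with electrophilic trapping of the resulting aryllithium, together with the generation of 3-alkoxybenzynes from 3-fluoroanisole-type arenes. No stereocentre is formed: the C2–O bond is never broken, so C2 is retained and C3 and C4 are spectators. The step needs site-selective lithiation and regioselective alkoxide addition; the first is secured by the doubly activated C8–H (the excess of base re-lithiates any C8–H formed by proton return from the amine), the second by the tether length and by the polarisation of the aryne by O7, which both send oxygen to C8a and the charge to C8, while the triisopropylsilyl group on O4 is remote from the carbanion and too bulky to migrate.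

Step 11
Reactants: 22 8-hydroxyflavan of unit A; 11 benzyl bromide
Product: 23 (2R,3S,4R)-3,7,8-tris(benzyloxy)-2-[4-(benzyloxy)phenyl]-4-(triisopropylsilyloxy)chroman
Conditions: K2CO3, DMF, rt
Reagents that add atoms: none
Why: Williamson ether synthesis: only the phenol is acidic enough to be alkylated with K2CO3, and capping it protects the electron-rich ring A from oxidation in step 13.

Step 12
Reactants: 23 silyl ether of unit A
Product: 24 (2R,3R,4R)-3,7,8-tris(benzyloxy)-2-[4-(benzyloxy)phenyl]chroman-4-ol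
Conditions: Bu4NF, THF, rt
Reagents that add atoms: none
Why: Fluoride-induced desilylation under basic, non-ionising conditions frees the C4 hydroxyl without acid, so the labile benzylic C4–O bond should not be solvolysed.

Step 13
Reactants: 24 all-cis 4-ol of unit A
Product: 25 (2R,3S)-3,7,8-tris(benzyloxy)-2-[4-(benzyloxy)phenyl]chroman-4-one (2,3-cis)
Conditions: Dess–Martin periodinane, NaHCO3, CH2Cl2, 0 °C → rt
Reagents that add atoms: none
Why: Dess–Martin oxidation of the benzylic alcohol under hydrogencarbonate buffering gives the 2,3-cis ketone under near-neutral conditions that should not epimerise the α-benzyloxy centre C3.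

Step 14
Reactants: 17 open-chain fluoroaryl alcohol
Product: 26 (2R,3R)-2-(benzyloxy)-1-[4-(benzyloxy)phenyl]-3-[4-(benzyloxy)-2-fluorophenyl]-3-(triisopropylsilyloxy)propan-1-one
Conditions: Dess–Martin periodinane, NaHCO3, CH2Cl2, rt
Reagents that add atoms: none
Why: Dess–Martin oxidation of the free benzylic alcohol to the aryl ketone removes the configuration at the future C2 so that it can be set again with the opposite sense.

Step 15
Reactants: 26 α-benzyloxy aryl ketone
Product: 27 (1S,2S,3R)-2-(benzyloxy)-1-[4-(benzyloxy)phenyl]-3-[4-(benzyloxy)-2-fluorophenyl]-3-(triisopropylsilyloxy)propan-1-ol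
Conditions: Zn(BH4)2, Et2O, −20 → 0 °C
Reagents that add atoms: none
Why: Chelation-controlled (Cram chelate) reduction as in step 7: divalent zinc bridges the carbonyl and the α-benzyloxy oxygen and hydride enters opposite the silyloxy(aryl)methyl branch, so the carbinol (1S) is formed anti to the benzyloxy group and 27 is the C1 epimer of 17.

Step 16
Reactants: 27 epimeric open-chain fluoroaryl alcohol
Product: 32 (2S,3S,4R)-3,7-bis(benzyloxy)-2-[4-(benzyloxy)phenyl]-4-(triisopropylsilyloxy)chroman-8-ol, via C8-lithiated fluoroarene alkoxide 28 (not isolated), via aryne alkoxide 29 (not isolated), via 8-lithioflavan 30 (not isolated), via C8 dimethyl boronate 31 (not isolated)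
Conditions: lithium 2,2,6,6-tetramethylpiperidide (3.5 equiv), THF, −78 → −20 °C; B(OMe)3, −78 → 0 °C; 30% H2O2, aq. NaOH, 0 °C
Reagents that add atoms: hydrogen peroxide, OO
Why: The anionic aryne cyclisation, borylation and oxidation of step 10 applied to the epimeric alcohol: 6-exo-dig closure of ring C by the C2 alkoxide on C8a with retention at C2 should give the 2,3-trans-3,4-cis flavan, no stereocentre being formed in the step.

Step 17
Reactants: 32 8-hydroxyflavan of unit B; 11 benzyl bromide
Product: 33 (2S,3S,4R)-3,7,8-tris(benzyloxy)-2-[4-(benzyloxy)phenyl]-4-(triisopropylsilyloxy)chroman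
Conditions: K2CO3, DMF, rt
Reagents that add atoms: none
Why: Williamson ether synthesis on the only acidic hydroxyl, as in step 11.

Step 18
Reactants: 33 silyl ether of unit B
Product: 34 (2S,3R,4R)-3,7,8-tris(benzyloxy)-2-[4-(benzyloxy)phenyl]chroman-4-ol
Conditions: Bu4NF, THF, rt
Reagents that add atoms: none
Why: Fluoride-induced desilylation as in step 12 frees the C4 hydroxyl of unit B without acid, so the 3,4-cis configuration set in step 7 is kept.

Step 19
Reactants: 25 2,3-cis ketone of unit A; 34 3,4-cis 4-ol of unit B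
Product: 37 (2R,3R,4R)-3,7,8-tris(benzyloxy)-2-[4-(benzyloxy)phenyl]chroman-4-yl (2S,3R,4R)-3,7,8-tris(benzyloxy)-2-[4-(benzyloxy)phenyl]chroman-4-yl ether, via trimethylsilyl ether 35 (not isolated), via oxocarbenium triflate 36 (not isolated)
Conditions: 34, (Me3Si)2NH, Me3SiOTf (1 mol %), CH2Cl2, rt, then evaporation; 25, Et3SiH, Me3SiOTf (0.3 equiv), CH2Cl2, −78 °C; Et3N
Reagents that add atoms: none
Why: Reductive etherification of a ketone with an alkoxysilane: silyl triflate activation of the carbonyl of 25, addition of 35 and loss of siloxide give oxocarbenium ion 36, and Et3SiH delivers hydride to C4 of unit A anti to the axial C3 benzyloxy group and to the C2 aryl group, which makes the new C4–O bond cis to O3 (4R), while C4 of unit B should not be ionised at −78 °C and keeps its configuration.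

Step 20
Reactants: 37 octabenzyl ether of the target
Product: 38 (2R,3R,4R)-2-(4-hydroxyphenyl)-4-{[(2S,3R,4R)-3,7,8-trihydroxy-2-(4-hydroxyphenyl)chroman-4-yl]oxy}chroman-3,7,8-triol
Conditions: H2 (1 atm), Pd(OH)2 on carbon, THF/MeOH, rt
Reagents that add atoms: none
Why: Catalytic hydrogenolysis of the eight benzyl ethers under neutral conditions; primary O-benzyl groups are cleaved much faster than the hindered ring benzylic C4–O and C2–O1 bonds, so the reaction is stopped once debenzylation is complete.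

Compound list
1 | (S)-4-benzyloxazolidin-2-one | O=C1N[C@@H](Cc2ccccc2)CO1 | starting material
2 | benzyloxyacetyl chloride | O=C(Cl)COCc1ccccc1 | starting material
3 | (S)-4-benzyl-3-(benzyloxyacetyl)oxazolidin-2-one | O=C(COCc1ccccc1)N1[C@@H](Cc2ccccc2)COC1=O | intermediate
4 | 4-(benzyloxy)benzaldehyde | O=Cc1ccc(OCc2ccccc2)cc1 | starting material
5 | (4S)-4-benzyl-3-[(Z)-2-(benzyloxy)-1-(dibutylboranyloxy)ethenyl]oxazolidin-2-one (Z boron enolate, formed in situ) | CCCCB(CCCC)O/C(=C\OCc1ccccc1)N1[C@@H](Cc2ccccc2)COC1=O | intermediate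
6 | (4S)-4-benzyl-3-[(2S,3R)-2-(benzyloxy)-3-[4-(benzyloxy)phenyl]-3-(dibutylboranyloxy)propanoyl]oxazolidin-2-one (boron aldolate, formed in situ) | c1ccccc1COc1ccc(cc1)[C@@H](OB(CCCC)CCCC)[C@H](OCc1ccccc1)C(=O)N1[C@@H](Cc2ccccc2)COC1=O | intermediate
7 | (4S)-4-benzyl-3-[(2S,3R)-2-(benzyloxy)-3-[4-(benzyloxy)phenyl]-3-hydroxypropanoyl]oxazolidin-2-one | c1ccccc1COc1ccc(cc1)[C@@H](O)[C@H](OCc1ccccc1)C(=O)N1[C@@H](Cc2ccccc2)COC1=O | intermediate
8 | (2S,3R)-2-(benzyloxy)-3-[4-(benzyloxy)phenyl]-3-hydroxy-N-methoxy-N-methylpropanamide | c1ccccc1COc1ccc(cc1)[C@@H](O)[C@H](OCc1ccccc1)C(=O)N(C)OC | intermediate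
9 | (2S,3R)-2-(benzyloxy)-3-[4-(benzyloxy)phenyl]-N-methoxy-N-methyl-3-(triethylsilyloxy)propanamide | c1ccccc1COc1ccc(cc1)[C@@H](O[Si](CC)(CC)CC)[C@H](OCc1ccccc1)C(=O)N(C)OC | intermediate
10 | 4-bromo-3-fluorophenol | Oc1ccc(Br)c(F)c1 | starting material
11 | benzyl bromide | BrCc1ccccc1 | starting material
12 | 4-(benzyloxy)-1-bromo-2-fluorobenzene | Fc1cc(OCc2ccccc2)ccc1Br | intermediate
13 | [4-(benzyloxy)-2-fluorophenyl]magnesium chloride (LiCl complex, formed in situ) | Fc1cc(OCc2ccccc2)ccc1[Mg]Cl | intermediate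
14 | (2S,3R)-2-(benzyloxy)-1-[4-(benzyloxy)-2-fluorophenyl]-3-[4-(benzyloxy)phenyl]-3-(triethylsilyloxy)propan-1-one | c1ccccc1COc1ccc(cc1)[C@@H](O[Si](CC)(CC)CC)[C@H](OCc1ccccc1)C(=O)c1ccc(OCc2ccccc2)cc1F | intermediate
15 | (1R,2R,3R)-2-(benzyloxy)-1-[4-(benzyloxy)-2-fluorophenyl]-3-[4-(benzyloxy)phenyl]-3-(triethylsilyloxy)propan-1-ol | c1ccccc1COc1ccc(cc1)[C@@H](O[Si](CC)(CC)CC)[C@H](OCc1ccccc1)[C@H](O)c1ccc(OCc2ccccc2)cc1F | intermediate
16 | (1R,2S,3R)-2-(benzyloxy)-1-[4-(benzyloxy)phenyl]-3-[4-(benzyloxy)-2-fluorophenyl]-1-(triethylsilyloxy)-3-(triisopropylsilyloxy)propane | c1ccccc1COc1ccc(cc1)[C@@H](O[Si](CC)(CC)CC)[C@H](OCc1ccccc1)[C@H](O[Si](C(C)C)(C(C)C)C(C)C)c1ccc(OCc2ccccc2)cc1F | intermediate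
17 | (1R,2S,3R)-2-(benzyloxy)-1-[4-(benzyloxy)phenyl]-3-[4-(benzyloxy)-2-fluorophenyl]-3-(triisopropylsilyloxy)propan-1-ol | c1ccccc1COc1ccc(cc1)[C@@H](O)[C@H](OCc1ccccc1)[C@H](O[Si](C(C)C)(C(C)C)C(C)C)c1ccc(OCc2ccccc2)cc1F | intermediate
18 | lithium alkoxide of 17 lithiated at C3 of the fluoroaryl ring, the future C8 (formed in situ) | c1ccccc1COc1ccc(cc1)[C@@H](O[Li])[C@H](OCc1ccccc1)[C@H](O[Si](C(C)C)(C(C)C)C(C)C)c1ccc(OCc2ccccc2)c([Li])c1F | intermediate
19 | lithium alkoxide carrying the 3-(benzyloxy)benzyne ring, the C8–C8a aryne (formed in situ) | c1ccccc1COc1ccc(cc1)[C@@H](O[Li])[C@H](OCc1ccccc1)[C@H](O[Si](C(C)C)(C(C)C)C(C)C)C1=CC=C(OCc2ccccc2)C#C1 | intermediate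
20 | (2R,3S,4R)-3,7-bis(benzyloxy)-2-[4-(benzyloxy)phenyl]-8-lithio-4-(triisopropylsilyloxy)chroman (formed in situ) | c1ccccc1COc1ccc([C@H]2Oc3c(ccc(OCc4ccccc4)c3[Li])[C@@H](O[Si](C(C)C)(C(C)C)C(C)C)[C@H]2OCc4ccccc4)cc1 | intermediate
21 | dimethyl [(2R,3S,4R)-3,7-bis(benzyloxy)-2-[4-(benzyloxy)phenyl]-4-(triisopropylsilyloxy)chroman-8-yl]boronate (formed in situ) | c1ccccc1COc1ccc([C@H]2Oc3c(ccc(OCc4ccccc4)c3B(OC)OC)[C@@H](O[Si](C(C)C)(C(C)C)C(C)C)[C@H]2OCc4ccccc4)cc1 | intermediate
22 | (2R,3S,4R)-3,7-bis(benzyloxy)-2-[4-(benzyloxy)phenyl]-4-(triisopropylsilyloxy)chroman-8-ol | c1ccccc1COc1ccc([C@H]2Oc3c(ccc(OCc4ccccc4)c3O)[C@@H](O[Si](C(C)C)(C(C)C)C(C)C)[C@H]2OCc4ccccc4)cc1 | intermediate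
23 | (2R,3S,4R)-3,7,8-tris(benzyloxy)-2-[4-(benzyloxy)phenyl]-4-(triisopropylsilyloxy)chroman | c1ccccc1COc1ccc([C@H]2Oc3c(ccc(OCc4ccccc4)c3OCc4ccccc4)[C@@H](O[Si](C(C)C)(C(C)C)C(C)C)[C@H]2OCc4ccccc4)cc1 | intermediate
24 | (2R,3R,4R)-3,7,8-tris(benzyloxy)-2-[4-(benzyloxy)phenyl]chroman-4-ol | c1ccccc1COc1ccc([C@H]2Oc3c(ccc(OCc4ccccc4)c3OCc4ccccc4)[C@@H](O)[C@H]2OCc4ccccc4)cc1 | intermediate
25 | (2R,3S)-3,7,8-tris(benzyloxy)-2-[4-(benzyloxy)phenyl]chroman-4-one | c1ccccc1COc1ccc([C@H]2Oc3c(ccc(OCc4ccccc4)c3OCc4ccccc4)C(=O)[C@H]2OCc4ccccc4)cc1 | intermediate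
26 | (2R,3R)-2-(benzyloxy)-1-[4-(benzyloxy)phenyl]-3-[4-(benzyloxy)-2-fluorophenyl]-3-(triisopropylsilyloxy)propan-1-one | c1ccccc1COc1ccc(cc1)C(=O)[C@H](OCc1ccccc1)[C@H](O[Si](C(C)C)(C(C)C)C(C)C)c1ccc(OCc2ccccc2)cc1F | intermediate
27 | (1S,2S,3R)-2-(benzyloxy)-1-[4-(benzyloxy)phenyl]-3-[4-(benzyloxy)-2-fluorophenyl]-3-(triisopropylsilyloxy)propan-1-ol | c1ccccc1COc1ccc(cc1)[C@H](O)[C@H](OCc1ccccc1)[C@H](O[Si](C(C)C)(C(C)C)C(C)C)c1ccc(OCc2ccccc2)cc1F | intermediate
28 | lithium alkoxide of 27 lithiated at C3 of the fluoroaryl ring, the future C8 (formed in situ) | c1ccccc1COc1ccc(cc1)[C@H](O[Li])[C@H](OCc1ccccc1)[C@H](O[Si](C(C)C)(C(C)C)C(C)C)c1ccc(OCc2ccccc2)c([Li])c1F | intermediate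
29 | epimeric lithium alkoxide carrying the 3-(benzyloxy)benzyne ring, the C8–C8a aryne (formed in situ) | c1ccccc1COc1ccc(cc1)[C@H](O[Li])[C@H](OCc1ccccc1)[C@H](O[Si](C(C)C)(C(C)C)C(C)C)C1=CC=C(OCc2ccccc2)C#C1 | intermediate
30 | (2S,3S,4R)-3,7-bis(benzyloxy)-2-[4-(benzyloxy)phenyl]-8-lithio-4-(triisopropylsilyloxy)chroman (formed in situ) | c1ccccc1COc1ccc([C@@H]2Oc3c(ccc(OCc4ccccc4)c3[Li])[C@@H](O[Si](C(C)C)(C(C)C)C(C)C)[C@H]2OCc4ccccc4)cc1 | intermediate
31 | dimethyl [(2S,3S,4R)-3,7-bis(benzyloxy)-2-[4-(benzyloxy)phenyl]-4-(triisopropylsilyloxy)chroman-8-yl]boronate (formed in situ) | c1ccccc1COc1ccc([C@@H]2Oc3c(ccc(OCc4ccccc4)c3B(OC)OC)[C@@H](O[Si](C(C)C)(C(C)C)C(C)C)[C@H]2OCc4ccccc4)cc1 | intermediate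
32 | (2S,3S,4R)-3,7-bis(benzyloxy)-2-[4-(benzyloxy)phenyl]-4-(triisopropylsilyloxy)chroman-8-ol | c1ccccc1COc1ccc([C@@H]2Oc3c(ccc(OCc4ccccc4)c3O)[C@@H](O[Si](C(C)C)(C(C)C)C(C)C)[C@H]2OCc4ccccc4)cc1 | intermediate
33 | (2S,3S,4R)-3,7,8-tris(benzyloxy)-2-[4-(benzyloxy)phenyl]-4-(triisopropylsilyloxy)chroman | c1ccccc1COc1ccc([C@@H]2Oc3c(ccc(OCc4ccccc4)c3OCc4ccccc4)[C@@H](O[Si](C(C)C)(C(C)C)C(C)C)[C@H]2OCc4ccccc4)cc1 | intermediate
34 | (2S,3R,4R)-3,7,8-tris(benzyloxy)-2-[4-(benzyloxy)phenyl]chroman-4-ol | c1ccccc1COc1ccc([C@@H]2Oc3c(ccc(OCc4ccccc4)c3OCc4ccccc4)[C@@H](O)[C@H]2OCc4ccccc4)cc1 | intermediate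
35 | (2S,3S,4R)-3,7,8-tris(benzyloxy)-2-[4-(benzyloxy)phenyl]-4-(trimethylsilyloxy)chroman (formed in situ) | c1ccccc1COc1ccc([C@@H]2Oc3c(ccc(OCc4ccccc4)c3OCc4ccccc4)[C@@H](O[Si](C)(C)C)[C@H]2OCc4ccccc4)cc1 | intermediate
36 | oxocarbenium triflate from 25 and 35: C4 of unit A doubly bonded to the ether oxygen that carries the (2S,3S,4R)-flavan-4-yl group of unit B (formed in situ) | c1ccccc1COc1ccc([C@H]2Oc3c(ccc(OCc4ccccc4)c3OCc4ccccc4)C(=[O+][C@@H]5c6ccc(OCc7ccccc7)c(OCc7ccccc7)c6O[C@@H](c6ccc(OCc7ccccc7)cc6)[C@@H]5OCc6ccccc6)[C@H]2OCc4ccccc4)cc1.[O-]S(=O)(=O)C(F)(F)F | intermediate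
37 | (2R,3R,4R)-3,7,8-tris(benzyloxy)-2-[4-(benzyloxy)phenyl]chroman-4-yl (2S,3R,4R)-3,7,8-tris(benzyloxy)-2-[4-(benzyloxy)phenyl]chroman-4-yl ether | c1ccccc1COc1ccc([C@H]2Oc3c(ccc(OCc4ccccc4)c3OCc4ccccc4)[C@@H](O[C@@H]5c6ccc(OCc7ccccc7)c(OCc7ccccc7)c6O[C@@H](c6ccc(OCc7ccccc7)cc6)[C@@H]5OCc6ccccc6)[C@H]2OCc4ccccc4)cc1 | intermediate
38 | (2R,3R,4R)-2-(4-hydroxyphenyl)-4-{[(2S,3R,4R)-3,7,8-trihydroxy-2-(4-hydroxyphenyl)chroman-4-yl]oxy}chroman-3,7,8-triol (CNP0241481.1) | Oc1ccc([C@H]2Oc3c(ccc(O)c3O)[C@@H](O[C@@H]3c4ccc(O)c(O)c4O[C@@H](c4ccc(O)cc4)[C@@H]3O)[C@H]2O)cc1 | target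

Total step count: 20. Longest linear sequence: 15 steps (steps 1–4, 6–9 and 14–20).

Steps most likely to fail

Step 19. The silyl triflate may ionise the electron-rich benzylic C4–O bond of 35, or of 37 on the side of unit A, faster than the hindered oxocarbenium ion 36 is formed and reduced. The silane would then reduce the resulting cations to 4-deoxyflavans, or C4 of unit B would lose its configuration. The fallback reverses the roles of the two units and sets out from 34 and from 24, the alcohol of unit A before step 13. Alcohol 34 is treated with phenylmethanethiol and ZnI2 in CH2Cl2 at 0 °C to give (2S,3S)-4-(benzylsulfanyl)-3,7,8-tris(benzyloxy)-2-[4-(benzyloxy)phenyl]chroman F3, of which either C4 epimer serves. F3 and 24 are then joined with AgBF4 and 2,6-di-tert-butylpyridine in CH2Cl2 at 0 °C. This thiophilic activation, known for interflavanyl bond formation from 4-thioflavans, ionises only unit B, so C4 of unit A keeps the configuration set in step 7. The cation of unit B is taken up by O4 of 24, expected pseudo-axially on the face anti to its C2 aryl group, which is the 3,4-cis sense; a C4 epimer at unit B, if formed, would have to be separated. The fallback rejoins the route at 37.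

Step 10 (and step 16, the same reaction on the C1 epimer). Lithiation may stray to the methylene groups of the benzyl ethers, the amide base may add to the aryne before the alkoxide closes ring C, or the C8 anion may be protonated before it is borylated. The fallback makes the two bonds one after the other with known reactions. From 17, KH in DMF at 0 °C → rt brings about intramolecular nucleophilic aromatic substitution of the C8a fluoride by the C2 alkoxide, with retention at C2, to give (2R,3S,4R)-3,7-bis(benzyloxy)-2-[4-(benzyloxy)phenyl]-4-(triisopropylsilyloxy)chroman F1. Directed ortho-lithiation of F1 at C8, between O1 and the O7 benzyl ether, follows with lithium 2,2,6,6-tetramethylpiperidide in the presence of B(OiPr)3 in THF at −78 °C (in situ trapping), and H2O2 with aq. NaOH returns to 22. The same detour from 27 gives (2S,3S,4R)-3,7-bis(benzyloxy)-2-[4-(benzyloxy)phenyl]-4-(triisopropylsilyloxy)chroman F2 and rejoins the route at 32.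

Step 20. Hydrogenolysis may not stop at the benzyl ethers but also cleave the doubly benzylic C4–O–C4 ether or the C2–O1 bonds, which would split the dimer into flavan-3-ols. The fallback sets out from 37 and removes the eight benzyl groups by electron transfer instead of on a metal surface: lithium 4,4'-di-tert-butylbiphenylide in THF at −78 °C, then NH4Cl, gives 38 directly. The radical anion should transfer its electron to the unsubstituted phenyl rings of the benzyl groups and not to the electron-rich oxygenated rings that flank the interflavanyl ether; no new compound lies on this path.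

Further compounds
F1 | step 10 | (2R,3S,4R)-3,7-bis(benzyloxy)-2-[4-(benzyloxy)phenyl]-4-(triisopropylsilyloxy)chroman | c1ccccc1COc1ccc([C@H]2Oc3cc(OCc4ccccc4)ccc3[C@@H](O[Si](C(C)C)(C(C)C)C(C)C)[C@H]2OCc4ccccc4)cc1
F2 | step 16 | (2S,3S,4R)-3,7-bis(benzyloxy)-2-[4-(benzyloxy)phenyl]-4-(triisopropylsilyloxy)chroman | c1ccccc1COc1ccc([C@@H]2Oc3cc(OCc4ccccc4)ccc3[C@@H](O[Si](C(C)C)(C(C)C)C(C)C)[C@H]2OCc4ccccc4)cc1
F3 | step 19 | (2S,3S)-4-(benzylsulfanyl)-3,7,8-tris(benzyloxy)-2-[4-(benzyloxy)phenyl]chroman (C4 epimers) | c1ccccc1COc1ccc([C@@H]2Oc3c(ccc(OCc4ccccc4)c3OCc4ccccc4)C(SCc4ccccc4)[C@H]2OCc4ccccc4)cc1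
F0 | step 20 | none | none
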